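**Retrosynthetic overview**
1. Last disconnections: the two silyl ethers and the C8 ester, giving a macrocyclic 8-hydroxy lactone and (S)-4-silyloxy-3-methylbutanoic acid (from (S)-β-methyl-γ-butyrolactone).
2. Key disconnection: C7–C8. The C8 aldehyde becomes a samarium ketyl (nucleophilic carbonyl carbon) that attacks the electrophilic β-carbon C7 of a butenolide; this closes the ten-membered ring and sets C7, C8 and C11.
3. The butenolide (C6 stereocentre) comes from a Z-enal and ethyl 2-(bromomethyl)acrylate by catalytic asymmetric chromium allylation (β-acrylate anion equivalent), then an exo-to-endo alkene shift.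
4. C3–C4 comes from an alkyl-9-BBN and ethyl 4-silyloxybut-2-ynoate by copper-catalysed syn-hydroalkylation (fixes C4=C5); the Z-C1=C10 alkene comes from 4-methyl-5,6-dihydro-2H-pyran-2-one.
5. Ring order: butenolide first, ten-membered carbocycle second.

Assumption: 4-methyl-5,6-dihydro-2H-pyran-2-one and (S)-4-methyloxolan-2-one are taken as catalogue starting materials. Positions are given in germacrane numbering (C6 lactone carbinol, C7 ring-fusion carbon, C8 ester carbinol, C11 α-methyl carbon, C15 the CH2OH carbon). TBS = tert-butyldimethylsilyl.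

**Route**

Step 1
Reactants: 1 4-methyl-5,6-dihydro-2H-pyran-2-one
Product: 3 (3Z)-3-methylhexa-3,5-dien-1-ol, via lactol 2 (not isolated)
Conditions: i-Bu2AlH (1.1 equiv), CH2Cl2, −78 °C; then Ph3PCH3Br, KOtBu, THF, −78 °C to rt
Reagents that add atoms: methylenetriphenylphosphorane (from Ph3PCH3Br and KOtBu), C=P(c1ccccc1)(c1ccccc1)c1ccccc1
Why: At −78 °C i-Bu2AlH reduces the unsaturated lactone only to the lactol, whose ring-opened Z-hydroxy-enal is methylenated by the ylide (Wittig reaction), so the ring-enforced Z geometry of the trisubstituted C1=C10 alkene (C9 cis to C2) is carried into the diene.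

Step 2
Reactants: 4 tert-butyldimethyl(prop-2-yn-1-yloxy)silane
Product: 6 ethyl 4-[(tert-butyldimethylsilyl)oxy]but-2-ynoate, via lithium acetylide 5 (not isolated)
Conditions: n-BuLi, THF, −78 °C; ClCO2Et, −78 to 0 °C
Reagents that add atoms: ethyl chloroformate, CCOC(=O)Cl
Why: Deprotonation of the terminal alkyne and C-acylation of the lithium acetylide with the chloroformate gives the ynoate (acetylide acylation).

Step 3
Reactants: 3 (3Z)-3-methylhexa-3,5-dien-1-ol; 6 ethyl 4-[(tert-butyldimethylsilyl)oxy]but-2-ynoate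
Product: 8 ethyl (2Z,6Z)-3-({[tert-butyl(dimethyl)silyl]oxy}methyl)-9-hydroxy-7-methylnona-2,6-dienoate, via alkylborane 7 (not isolated)
Conditions: 9-BBN (2.2 equiv), THF, 0 °C to rt; then 6, CuOAc (5 mol%), P(OPh)3 (10 mol%), KOtBu (20 mol%), t-BuOH (2 equiv), 1,4-dioxane, 40 °C
Reagents that add atoms: none
Why: 9-BBN hydroborates only the monosubstituted alkene with boron on the terminal carbon (the hydroxyl is capped as its borinate), and copper-catalysed conjugate addition of the B-alkyl group to the ynoate followed by protonation of the alkenylcopper by t-BuOH (syn-carbocupration, formal syn-hydroalkylation) puts the new chain cis to H5, so CH2OTBS and the ester end up cis (2Z), the geometry needed for C4=C5.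

Step 4
Reactants: 8 ethyl (2Z,6Z)-3-({[tert-butyl(dimethyl)silyl]oxy}methyl)-9-hydroxy-7-methylnona-2,6-dienoate
Product: 9 (2Z,6Z)-3-({[tert-butyl(dimethyl)silyl]oxy}methyl)-7-methylnona-2,6-diene-1,9-diol
Conditions: i-Bu2AlH (3.5 equiv), CH2Cl2, −78 °C; aq. KNaC4H4O6 work-up
Reagents that add atoms: none
Why: 1,2-Hydride reduction of the conjugated ester with i-Bu2AlH gives the allylic alcohol without touching the alkene geometry or the silyl ether.

Step 5
Reactants: 9 (2Z,6Z)-3-({[tert-butyl(dimethyl)silyl]oxy}methyl)-7-methylnona-2,6-diene-1,9-diol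
Product: 10 (2Z,6Z)-3-({[tert-butyl(dimethyl)silyl]oxy}methyl)-9-hydroxy-7-methylnona-2,6-dienal
Conditions: MnO2 (15 equiv), CH2Cl2, rt
Reagents that add atoms: none
Why: MnO2 oxidises the allylic primary alcohol selectively (allylic oxidation), leaving the homoallylic C8 hydroxyl and the Z geometry untouched.

Step 6
Reactants: 10 (2Z,6Z)-3-({[tert-butyl(dimethyl)silyl]oxy}methyl)-9-hydroxy-7-methylnona-2,6-dienal; 11 ethyl 2-(bromomethyl)prop-2-enoate
Product: 13 (5S)-5-[(1Z,5Z)-2-({[tert-butyl(dimethyl)silyl]oxy}methyl)-8-hydroxy-6-methylocta-1,5-dien-1-yl]-3-methylideneoxolan-2-one, via hydroxy ester 12 (not isolated)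
Conditions: CrCl2 (10 mol%), (S,S)-3,6-di-tert-butyl-1,8-bis(4-isopropyl-4,5-dihydrooxazol-2-yl)-9H-carbazole (12 mol%), Mn powder (2 equiv), Me3SiCl (2.4 equiv), i-Pr2NEt (1.3 equiv), THF, rt; aq. citric acid work-up; then PPTS (10 mol%), CH2Cl2, rt
Reagents that add atoms: none
Why: Catalytic asymmetric Nozaki–Hiyama–Kishi-type allylation in which divalent chromium (recycled by Mn) turns the allylic bromide into an allylchromium species, a β-acrylate anion (homoenolate-type) equivalent, that adds through its γ-carbon 1,2 to the Si face of the aldehyde under control of the chiral tridentate ligand, setting C6 (5S in 13; the antipodal ligand would give the enantiomer), after which the γ-hydroxy ester closes to the lactone under mild acid.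

Step 7
Reactants: 13 (5S)-5-[(1Z,5Z)-2-({[tert-butyl(dimethyl)silyl]oxy}methyl)-8-hydroxy-6-methylocta-1,5-dien-1-yl]-3-methylideneoxolan-2-one
Product: 14 (5R)-5-[(1Z,5Z)-2-({[tert-butyl(dimethyl)silyl]oxy}methyl)-8-hydroxy-6-methylocta-1,5-dien-1-yl]-3-methylfuran-2(5H)-one
Conditions: RhCl(PPh3)3 (5 mol%), Et3SiH (10 mol%), toluene, 80 °C
Reagents that add atoms: none
Why: A rhodium hydride formed from RhCl(PPh3)3 and Et3SiH adds to the exocyclic alkene and β-hydride elimination toward C7 moves the double bond into the ring (metal-hydride alkene isomerisation to the more stable conjugated butenolide); no base is present, so the acidic C6–H stereocentre is not touched (the descriptor changes from S to R only because the priorities change).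

Step 8
Reactants: 14 (5R)-5-[(1Z,5Z)-2-({[tert-butyl(dimethyl)silyl]oxy}methyl)-8-hydroxy-6-methylocta-1,5-dien-1-yl]-3-methylfuran-2(5H)-one
Product: 15 (3Z,7Z)-7-({[tert-butyl(dimethyl)silyl]oxy}methyl)-3-methyl-8-[(2R)-4-methyl-5-oxo-2,5-dihydrofuran-2-yl]octa-3,7-dienal
Conditions: Dess–Martin periodinane, NaHCO3, CH2Cl2, 0 °C; used crude
Reagents that add atoms: none
Why: Dess–Martin oxidation of the only free (primary) alcohol under buffered conditions gives the β,γ-unsaturated aldehyde without alkene migration or epimerisation of the butenolide.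

Step 9
Reactants: 15 (3Z,7Z)-7-({[tert-butyl(dimethyl)silyl]oxy}methyl)-3-methyl-8-[(2R)-4-methyl-5-oxo-2,5-dihydrofuran-2-yl]octa-3,7-dienal
Product: 16 (3S,3aR,4S,6Z,10Z,11aR)-10-({[tert-butyl(dimethyl)silyl]oxy}methyl)-4-hydroxy-3,6-dimethyl-3a,4,5,8,9,11a-hexahydrocyclodeca[b]furan-2(3H)-one
Conditions: SmI2 (3 equiv, 0.1 M in THF), t-BuOH (3 equiv), THF, −78 to 0 °C, 15 added over 4 h (final 2 mM), no HMPA
Reagents that add atoms: none
Why: Proposed new method: SmI2 reduces the aldehyde to a samarium ketyl, a carbonyl carbon of reversed (nucleophilic) polarity, which adds to the electrophilic β-carbon C7 of the butenolide, so two normally electrophilic carbons are joined and the ten-membered ring closes, the α-carbonyl radical then being reduced to a samarium enolate and protonated by t-BuOH; the closest known reactions are the SmI2-mediated ketyl–olefin coupling of aldehydes with acrylates and butenolides to γ-hydroxy esters and samarium ketyl cyclisations to medium rings; attack on C7 is expected anti to the C5 chain on C6 (7R, trans-fused lactone), with the bulky O–Sm group turned outward, anti to C6 (8S), and protonation of C11 on the face of the C8 alkoxide to give the more stable trans α,β-arrangement (11S).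

Step 10
Reactants: 17 (4S)-4-methyloxolan-2-one
Product: 20 (3S)-4-[(tert-butyldimethylsilyl)oxy]-3-methylbutanoic acid, via potassium carboxylate 18 (not isolated), via bis-silyl derivative 19 (not isolated)
Conditions: KOH (1.0 equiv), MeOH/H2O, rt, evaporate; then TBSCl (2.3 equiv), imidazole, DMF, rt; then K2CO3 (cat.), MeOH/THF/H2O, rt, work-up at pH 4–5
Reagents that add atoms: potassium hydroxide, [K+].[OH-]; tert-butyldimethylsilyl chloride, CC(C)(C)[Si](C)(C)Cl
Why: Saponification opens the lactone, silylation caps both the hydroxyl and the carboxylate, and mild carbonate hydrolysis cleaves only the labile silyl ester (standard hydroxy-acid protection); the stereocentre is not involved.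

Step 11
Reactants: 16 (3S,3aR,4S,6Z,10Z,11aR)-10-({[tert-butyl(dimethyl)silyl]oxy}methyl)-4-hydroxy-3,6-dimethyl-3a,4,5,8,9,11a-hexahydrocyclodeca[b]furan-2(3H)-one; 20 (3S)-4-[(tert-butyldimethylsilyl)oxy]-3-methylbutanoic acid
Product: 21 (3S,3aR,4S,6Z,10Z,11aR)-10-({[tert-butyl(dimethyl)silyl]oxy}methyl)-3,6-dimethyl-2-oxo-2,3,3a,4,5,8,9,11a-octahydrocyclodeca[b]furan-4-yl (3S)-4-[(tert-butyldimethylsilyl)oxy]-3-methylbutanoate
Conditions: DCC, DMAP, CH2Cl2, 0 °C to rt
Reagents that add atoms: none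
Why: Steglich esterification (carbodiimide, DMAP) acylates the only free hydroxyl with retention at C8, and the β-stereocentre of the acid cannot epimerise.

Step 12
Reactants: 21 (3S,3aR,4S,6Z,10Z,11aR)-10-({[tert-butyl(dimethyl)silyl]oxy}methyl)-3,6-dimethyl-2-oxo-2,3,3a,4,5,8,9,11a-octahydrocyclodeca[b]furan-4-yl (3S)-4-[(tert-butyldimethylsilyl)oxy]-3-methylbutanoate
Product: 22 (3S,3aR,4S,6Z,10Z,11aR)-10-(hydroxymethyl)-3,6-dimethyl-2-oxo-2,3,3a,4,5,8,9,11a-octahydrocyclodeca[b]furan-4-yl (3S)-4-hydroxy-3-methylbutanoate (CNP0160815.1)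
Conditions: HF·pyridine, pyridine, THF, 0 °C
Reagents that add atoms: none
Why: Buffered HF·pyridine cleaves both primary silyl ethers (fluoride desilylation) under conditions mild enough to avoid acid-induced transannular cyclisation of the 1(10),4-diene and lactonisation of the liberated γ-hydroxy ester.

**Compound list**
1 | 4-methyl-5,6-dihydro-2H-pyran-2-one | CC1=CC(=O)OCC1 | starting material
2 | 4-methyl-5,6-dihydro-2H-pyran-2-ol (lactol, as its aluminium alkoxide in the flask) | CC1=CC(O)OCC1 | intermediate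
3 | (3Z)-3-methylhexa-3,5-dien-1-ol | OCC/C(C)=C\C=C | intermediate
4 | tert-butyldimethyl(prop-2-yn-1-yloxy)silane | C#CCO[Si](C)(C)C(C)(C)C | starting material
5 | {3-[(tert-butyldimethylsilyl)oxy]prop-1-yn-1-yl}lithium | [Li]C#CCO[Si](C)(C)C(C)(C)C | intermediate
6 | ethyl 4-[(tert-butyldimethylsilyl)oxy]but-2-ynoate | CCOC(=O)C#CCO[Si](C)(C)C(C)(C)C | intermediate
7 | 9-[(3Z)-6-(9-borabicyclo[3.3.1]nonan-9-yloxy)-4-methylhex-3-en-1-yl]-9-borabicyclo[3.3.1]nonane | C1CCC2CCCC1B2CC/C=C(C)\CCOB1C2CCCC1CCC2 | intermediate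
8 | ethyl (2Z,6Z)-3-({[tert-butyl(dimethyl)silyl]oxy}methyl)-9-hydroxy-7-methylnona-2,6-dienoate | CCOC(=O)/C=C(\CO[Si](C)(C)C(C)(C)C)CC/C=C(C)\CCO | intermediate
9 | (2Z,6Z)-3-({[tert-butyl(dimethyl)silyl]oxy}methyl)-7-methylnona-2,6-diene-1,9-diol | OC/C=C(\CO[Si](C)(C)C(C)(C)C)CC/C=C(C)\CCO | intermediate
10 | (2Z,6Z)-3-({[tert-butyl(dimethyl)silyl]oxy}methyl)-9-hydroxy-7-methylnona-2,6-dienal | O=C/C=C(\CO[Si](C)(C)C(C)(C)C)CC/C=C(C)\CCO | intermediate
11 | ethyl 2-(bromomethyl)prop-2-enoate | C=C(CBr)C(=O)OCC | starting material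
12 | ethyl (4S,5Z,9Z)-6-({[tert-butyl(dimethyl)silyl]oxy}methyl)-4,12-dihydroxy-10-methyl-2-methylidenedodeca-5,9-dienoate | CCOC(=O)C(=C)C[C@H](O)/C=C(\CO[Si](C)(C)C(C)(C)C)CC/C=C(C)\CCO | intermediate
13 | (5S)-5-[(1Z,5Z)-2-({[tert-butyl(dimethyl)silyl]oxy}methyl)-8-hydroxy-6-methylocta-1,5-dien-1-yl]-3-methylideneoxolan-2-one | OCC/C(C)=C\CC/C(CO[Si](C)(C)C(C)(C)C)=C/[C@H]1OC(=O)C(=C)C1 | intermediate
14 | (5R)-5-[(1Z,5Z)-2-({[tert-butyl(dimethyl)silyl]oxy}methyl)-8-hydroxy-6-methylocta-1,5-dien-1-yl]-3-methylfuran-2(5H)-one | OCC/C(C)=C\CC/C(CO[Si](C)(C)C(C)(C)C)=C/[C@H]1OC(=O)C(C)=C1 | intermediate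
15 | (3Z,7Z)-7-({[tert-butyl(dimethyl)silyl]oxy}methyl)-3-methyl-8-[(2R)-4-methyl-5-oxo-2,5-dihydrofuran-2-yl]octa-3,7-dienal | O=CC/C(C)=C\CC/C(CO[Si](C)(C)C(C)(C)C)=C/[C@H]1OC(=O)C(C)=C1 | intermediate
16 | (3S,3aR,4S,6Z,10Z,11aR)-10-({[tert-butyl(dimethyl)silyl]oxy}methyl)-4-hydroxy-3,6-dimethyl-3a,4,5,8,9,11a-hexahydrocyclodeca[b]furan-2(3H)-one | C/C1=C/CC/C(CO[Si](C)(C)C(C)(C)C)=C/[C@H]2OC(=O)[C@@H](C)[C@@H]2[C@@H](O)C1 | intermediate
17 | (4S)-4-methyloxolan-2-one | O=C1C[C@H](C)CO1 | starting material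
18 | potassium (3S)-4-hydroxy-3-methylbutanoate | [K+].[O-]C(=O)C[C@H](C)CO | intermediate
19 | tert-butyldimethylsilyl (3S)-4-[(tert-butyldimethylsilyl)oxy]-3-methylbutanoate | CC(C)(C)[Si](C)(C)OC(=O)C[C@H](C)CO[Si](C)(C)C(C)(C)C | intermediate
20 | (3S)-4-[(tert-butyldimethylsilyl)oxy]-3-methylbutanoic acid | OC(=O)C[C@H](C)CO[Si](C)(C)C(C)(C)C | intermediate
21 | (3S,3aR,4S,6Z,10Z,11aR)-10-({[tert-butyl(dimethyl)silyl]oxy}methyl)-3,6-dimethyl-2-oxo-2,3,3a,4,5,8,9,11a-octahydrocyclodeca[b]furan-4-yl (3S)-4-[(tert-butyldimethylsilyl)oxy]-3-methylbutanoate | C/C1=C/CC/C(CO[Si](C)(C)C(C)(C)C)=C/[C@H]2OC(=O)[C@@H](C)[C@@H]2[C@@H](OC(=O)C[C@H](C)CO[Si](C)(C)C(C)(C)C)C1 | intermediate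
22 | (3S,3aR,4S,6Z,10Z,11aR)-10-(hydroxymethyl)-3,6-dimethyl-2-oxo-2,3,3a,4,5,8,9,11a-octahydrocyclodeca[b]furan-4-yl (3S)-4-hydroxy-3-methylbutanoate | C/C1=C/CC/C(CO)=C/[C@H]2OC(=O)[C@@H](C)[C@@H]2[C@@H](OC(=O)C[C@H](C)CO)C1 | target

**Step count**
Total: 12 steps. Longest linear sequence: 10 steps (1, 3, 4, 5, 6, 7, 8, 9, 11, 12).

**Three steps most likely to fail, with fallbacks**

Step 9 (samarium ketyl ring closure). The ten-membered closure competes with simple reduction of the aldehyde (which returns 14, recyclable through step 8), and the face of the ketyl that attacks C7 is the least predictable element of the route. The fallback sets out from 15: if the closure delivers the C8 epimer, (3S,3aR,4R,6Z,10Z,11aR)-10-({[tert-butyl(dimethyl)silyl]oxy}methyl)-4-hydroxy-3,6-dimethyl-3a,4,5,8,9,11a-hexahydrocyclodeca[b]furan-2(3H)-one F1, the ester is no longer made by acylation with retention. Instead F1 is esterified with acid 20 under Mitsunobu conditions (PPh3, DIAD, toluene, 0 °C), which inverts C8 by SN2 displacement and rejoins the route at 21.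

Step 6 (asymmetric chromium allylation of a Z-configured, β,β-disubstituted enal carrying a free hydroxyl; the sense and level of induction, and the following isomerisation in step 7, are the concerns). The fallback sets out from 10 and builds the butenolide from an alkyne instead. Zinc-mediated asymmetric alkynylation of 10 with propyne (Me2Zn, the ProPhenol ligand enantiomer that gives the 9R carbinol, toluene, 0 °C) gives the propargylic alcohol (3Z,7Z,9R)-7-({[tert-butyl(dimethyl)silyl]oxy}methyl)-3-methyldodeca-3,7-dien-10-yne-1,9-diol F2. Hydroxyl-directed trans-hydroalumination with NaAlH2(OCH2CH2OMe)2 and iodination (I2, −78 °C) gives the vinyl iodide (3Z,7Z,9R,10Z)-7-({[tert-butyl(dimethyl)silyl]oxy}methyl)-11-iodo-3-methyldodeca-3,7,10-triene-1,9-diol F3. Carbonylative lactonisation (PdCl2(PPh3)2, CO 1 atm, K2CO3, THF, 50 °C) then gives 14 directly, bypassing 13 and step 7.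

Step 3 (hydroboration of the dienol and copper-catalysed hydroalkylation with an unprotected hydroxyl). The fallback sets out from 3 and replaces the conjugate addition by a palladium cross-coupling with a stereodefined enol triflate. (tert-Butyldimethylsilyloxy)acetaldehyde and ethyl diazoacetate (SnCl2, CH2Cl2) give the β-keto ester ethyl 4-[(tert-butyldimethylsilyl)oxy]-3-oxobutanoate F4. E-selective triflation (Tf2O, aq. Me4NOH, hexane, 5 °C) gives the enol triflate ethyl (2E)-4-[(tert-butyldimethylsilyl)oxy]-3-{[(trifluoromethyl)sulfonyl]oxy}but-2-enoate F5. B-alkyl Suzuki–Miyaura coupling of F5 with borane 7 (made from 3 as in step 3; PdCl2(dppf), aq. K3PO4, THF/DMF, rt) proceeds with retention and rejoins the route at 8.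

**Further compounds**
F1 | step 9 | (3S,3aR,4R,6Z,10Z,11aR)-10-({[tert-butyl(dimethyl)silyl]oxy}methyl)-4-hydroxy-3,6-dimethyl-3a,4,5,8,9,11a-hexahydrocyclodeca[b]furan-2(3H)-one | C/C1=C/CC/C(CO[Si](C)(C)C(C)(C)C)=C/[C@H]2OC(=O)[C@@H](C)[C@@H]2[C@H](O)C1
F2 | step 6 | (3Z,7Z,9R)-7-({[tert-butyl(dimethyl)silyl]oxy}methyl)-3-methyldodeca-3,7-dien-10-yne-1,9-diol | CC#C[C@H](O)/C=C(\CO[Si](C)(C)C(C)(C)C)CC/C=C(C)\CCO
F3 | step 6 | (3Z,7Z,9R,10Z)-7-({[tert-butyl(dimethyl)silyl]oxy}methyl)-11-iodo-3-methyldodeca-3,7,10-triene-1,9-diol | C/C(I)=C/[C@H](O)/C=C(\CO[Si](C)(C)C(C)(C)C)CC/C=C(C)\CCO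
F4 | step 3 | ethyl 4-[(tert-butyldimethylsilyl)oxy]-3-oxobutanoate | CCOC(=O)CC(=O)CO[Si](C)(C)C(C)(C)C
F5 | step 3 | ethyl (2E)-4-[(tert-butyldimethylsilyl)oxy]-3-{[(trifluoromethyl)sulfonyl]oxy}but-2-enoate | CCOC(=O)/C=C(\CO[Si](C)(C)C(C)(C)C)OS(=O)(=O)C(F)(F)F
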